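(Readings and results are calculated with made-up constants, noise included.)

Left-handed substrate is the leftover to watch: in the north-east flask it averages 29.6 % of the combined charge, while left-handed product sits flat at a mean of 23.2 %.

the same everywhere: free catalyst 10 mol%; precatalyst 0.17 mol%
- north-east: left-handed substrate 0.10 M; right-handed substrate 0.10 M; partner 2.2 equiv; temperature 25 °C; the very flask that is asked about, followed so far
- south-east: left-handed substrate 0.20 M; right-handed substrate 0.20 M; partner 2.2 equiv; temperature 31 °C; run made earlier
- flask: left-handed substrate 0.10 M; right-handed substrate 0.10 M; partner 2.20 equiv; temperature 25 °C; time 4.0 h

| run | time / min | left-handed product / % | left-handed substrate / % |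
|---|---|---|---|
| north-east | 20.0 | 23 | 30 |
| north-east | 60.0 | 25 | 29 |
| north-east | 120 | 23 | 28 |
| north-east | 180 | 24 | 30 |
| north-east | 240 | 21 | 31 |
| south-east | 0.667 | 11 | 37 |
| south-east | 1.33 | 21 | 31 |
| south-east | 2.50 | 25 | 24 |
| south-east | 4.00 | 30 | 20 |
| south-east | 8.00 | 33 | 16 |

(each reading ± 1.5 percentage points)

- free catalyst is single-handed; left-handed substrate and right-handed substrate are mirror images of each other, charged as a racemate, each of them at the stated concentration
- left-handed product taken out counts as made
- the numbers in the tables scatter with a standard deviation of 1.5 percentage points
- "the catalyst" is free catalyst with its forms; racemization catalyst is a second catalyst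
- additions bring no volume worth counting

- autumn: at 4.0 h add free catalyst, 50.0 % of the amount charged, then wait 8.0 h
- summer: at 4.0 h add partner, 100 % of the amount charged, then wait 8.0 h
- noon: change nothing and wait 8.0 h more
- midnight: at 4.0 h raise the temperature by 25 K, then wait 8.0 h
- spring: at 4.0 h take out 90 % of the left-handed product then present, then wait 8.0 h

* left-handed product, in percent of the left-handed substrate and right-handed substrate together first charged, at 4.0 h
* what to do for the largest gain in left-handed product; "none" if nothing gains more than 2 percentage points (autumn / summer / noon / midnight / spring / none)
* left-handed product present, with what was taken out counted in, in percent of the left-handed substrate and right-handed substrate together first charged, after midnight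
* left-handed product present, with what was taken out counted in, in percent of the left-handed substrate and right-handed substrate together first charged, after spring

1. The fastest rung is the rise in the south-east run at 31 °C: its first reading gives a rate that covers the last reading of 33 % in a stall time of 2.00 min.

2. In the north-east flask, the plateau already stands at the first reading, 20.0 min.

3. The slowest rung is the plateau of the north-east flask: up to 240 min its readings show no rise beyond a scatter of 1.5 percentage points, so I read a stop with substrate present, and I suspect a loss of catalyst or of partner.

4. The plateaus do not choose between them: the last south-east reading over the north-east mean is 1.42, but those runs differ in both concentration and temperature, and at a fixed decay constant a first-order loss of partner and one of catalyst scale alike with concentration. My working assumption, which the readings do not prove, is a loss of partner, and for it I carry φ = 0.211, the partner yield, left-handed product made per partner charged.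

5. A fresh dose should pay φ times the dose, scaled by the left-handed substrate remaining against its start. For summer in the north-east flask I reckon a gain of 14 points, and for the other options I expect no gain, with the product staying near 23.2 %.

6. The forecast gives 23 % now, 23.5 % after midnight and 23.5 % after spring, close to my figure, but it differs from me by choosing autumn: “Fresh catalyst should restart the reaction”.

7. The flask gives 22.8 % now, 22.8 % after midnight and 22.8 % after spring; the best option is summer, gaining 15 points against 0 points for autumn.

    partner + free catalyst + left-handed substrate → free catalyst + left-handed product (k = 44.0 /M²/min, Ea = 36.0 kJ/mol)
    partner + free catalyst + right-handed substrate → free catalyst + right-handed product (k = 18.0 /M²/min, Ea = 57.0 kJ/mol)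
    left-handed substrate + racemization catalyst ⇌ right-handed substrate + racemization catalyst, rate k3*[racemization catalyst]*[left-handed substrate] forward; the back reaction follows from the equilibrium constant (k = 21.0 /M/min, Ea = 39.0 kJ/mol)
    partner → decomposed reagent (k = 0.110 /min, Ea = 84.0 kJ/mol)
    2 racemization catalyst ⇌ resting dimer (K = 24.0 /M, k = 11.0 /M/min, Ea = 38.0 kJ/mol, ΔH = −38.0 kJ/mol)
    partner + precatalyst → racemization catalyst + spent reagent (k = 0.630 /M/min, Ea = 73.0 kJ/mol)
    (constants at 25 °C)

8. After 240 min in the flask, partner, the limiting reagent, stands at 0 % and free catalyst at 100 %. With the simulated 30.8 % of left-handed substrate, φ gives a dose gain of 14 points, against the 15 points found. In the neighbouring flask with 40 mol% of free catalyst, left-handed product reaches 39.2 %, so φ rises to 0.356. Partner there also stands at 0 %, and decomposed reagent reaches 0.0952 M, against 0.152 M in the flask.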